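## The problem

Lespeflorin B1 (24) is a 2,3-trans-dihydroflavonol: a chroman-4-one (rings A and C) with a 4-hydroxyphenyl ring B at C2, a free hydroxyl at C3, free phenols at C7 and C4', and a prenyl group ortho to each phenol, at C6 and C3'. Ring C holds the only two stereocentres, C2 (R, benzylic, bonded to O1) and C3 (R, α to the C4 ketone). They are adjacent and the trans, diequatorial arrangement is the more stable one, so a secure C3 centre can dictate C2 if C2 is formed reversibly; nothing can later correct C3. Both centres are labile: C2 opens through the 4'-phenol (para-quinone methide) or through the C3 enolate, and in base the α-ketol oxidises to the flavonol or contracts to a benzofuranone. The two trisubstituted olefins rule out hydrogenolysis and strong electrophiles, and each sits beside a phenol that adds to it under acid to give a dimethylchroman. Regiochemistry matters twice: ring A must carry its prenyl at C6, not at the usually more reactive C8, and ring B only at C3'. The enabling feature is that C2 lies para to the 4'-OH and is therefore a latent para-quinone methide carbon, while ring B with C2, C3 and C4 is the carbon skeleton of tyrosine, C3 being the former α-carbon and C4 the carboxyl carbon. The (R) configuration needed at C3 is that of D-tyrosine.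

## Retrosynthesis

**Endgame, C3'–C1''' bond.** Target 24 is traced to its 7-O-methoxymethyl ether 23. The ring B prenyl bond of 23 is cut by an aromatic Claisen transform to the 1,1-dimethylallyl ether 21, which comes from propargyl ether 20 and so from phenol 18 and 3-chloro-3-methylbut-1-yne (19). Direct C-prenylation of ring B would give O/C and mono/bis mixtures; the sigmatropic route uses the 4'-OH that the key step leaves free, and has one outcome because the two ortho positions of ring B are equivalent. The forward steps must spare the α-ketol, so the alkylation is run cold and the rearrangement in a weakly basic medium.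

**Key disconnection, O1–C2.** Flavanone 18 is opened at O1–C2. Unlike a cut at C4–C4a or C2–C3, this removes ring C and the C2 stereocentre together and leaves the open-chain α-hydroxy ketone 16, with one stereocentre and a plain para-substituted phenol as ring B. In the forward sense 16 loses two electrons and two protons: ring B is oxidised to quinone methide 17 and the ring A phenol adds to its exocyclic carbon. The reaction must choose ring B over ring A and over the prenyl olefin, stop after two electrons, and place C2 trans to the C3 hydroxyl. This is why ring B stays unprenylated until after this step (an ortho-prenyl phenol would open an ortho-quinone methide pathway) and why O7 stays protected (a free 7-OH would be the most acidic and most easily oxidised phenol).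

**Unmasking.** Ketone 16 is the selectively deprotected form of diol 15, which comes from the bis-silyl ether 14. The two methoxymethyl ethers of 15 differ only in their position relative to the ketone, and the forward step must cleave the ortho one alone. Carrying both ring A oxygens in the same form keeps the ring A synthesis symmetrical and short.

**C4–C4a bond.** Ketone 14 is cut between the carbonyl carbon and ring A into aryllithium 12, made from bromide 5, and the N-methoxy-N-methylamide 11. A Friedel–Crafts acylation of a prenylated resorcinol would be neither regioselective nor compatible with the olefin; here the bromine fixes the acyl position and the amide stops the addition at the ketone. The forward reaction must not enolise the α-silyloxy amide.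

**Chiral pool.** Amide 11 is the silylated form of amide 10, made from hydroxy acid 9, which is the diazotisation product of D-tyrosine (6). The whole ring B–C2–C3–C4 unit and the C3 configuration are bought in one compound; the forward sequence only has to keep that centre.

**Ring A.** Bromide 5 comes from dibromide 2 by exchange of one of two equivalent bromines and allylation with prenyl bromide (3). Dibromide 2 is the bis(methoxymethyl) ether of 4,6-dibromoresorcinol (1). The halogen pattern of 1 places the prenyl group at the future C6 and the acyl group at the future C4a without any isomer problem.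

## Roads not taken

**Alternative 1:** Double aromatic Claisen rearrangement.
- **Cut:** both aryl–prenyl bonds, C6–C1'' and C3'–C1''', with ring C left intact.
- **Forward step:** the 8-iodo bis(1,1-dimethylallyl) ether A1 is heated with catalytic Eu(fod)3. Both ethers rearrange and both phenols are freed, giving A2; reductive removal of iodine would then lead to 24.
- **Merits:** both prenyl groups arrive in one late step, so the sensitive olefins see very few reagents. No organometallic prenylation is needed.
- **Weak points:** the 7-O ether would rearrange to C8 by preference, so iodine must be put on C8 as a blocking group and taken off again in the presence of two olefins and a benzylic C–O bond. The tertiary allyl ether at the acidic, iodine-flanked 7-OH is hard to make and ionises easily. Above all, the route does not address ring C: an enantioenriched dihydroflavonol core has to come from a separate asymmetric synthesis.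
- **Comparison:** this road is better in exposing the prenyl groups to fewer steps; the chosen plan carries the ring A prenyl from step 2 through an electrolysis. Against that, the chosen plan fixes ring A regiochemistry by the bromine pattern without a blocking group, and it builds ring C and both stereocentres from the chiral pool, which Alternative 1 leaves open.

**Alternative 2:** Ortho-quinoid ketene [4+2] cycloaddition.
- **Cut:** ring C across C3–C4 and O1–C2, giving benzodioxinone A3 and (E)-enol acetate A4.
- **Forward step:** irradiation of A3 releases ortho-quinoid ketene A5, which is meant to add across A4 under a chiral phosphoric acid to give acetate A6.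
- **Merits:** the most convergent plan. Two bonds, ring C and both stereocentres form in one step from fragments that already carry both prenyl groups.
- **Weak points:** the enol acetate is polarised so that its aryl-bearing carbon is the nucleophilic one, whereas the ketene carbon must bond to the acetoxy-bearing carbon, so the regiochemistry is mismatched. A short-lived neutral ketene gives a Brønsted acid little to hold, so absolute control is doubtful. Prenyl olefins can undergo [2+2] additions with the ketene or the excited carbonyl. Removing the C3 acetate needs base or acid at the most sensitive centre.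
- **Comparison:** on paper this road is shorter and more convergent than the chosen one. The chosen plan takes C3 from D-tyrosine and sets only C2, under thermodynamic control, with no reliance on an external chiral catalyst; that is the safer way to the single enantiomer.

**Alternative 3:** Parham-type acylation.
- **Cut:** C4–C4a, the same bond the chosen plan makes intermolecularly.
- **Forward step:** halogen–lithium exchange with t-BuLi at the bromine of amide A7 and intramolecular attack on the N-methoxy-N-methylamide closes ring C to give A8.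
- **Merits:** the ring closure is a known reaction type, both stereocentres are in place before it, and only deprotection remains afterwards.
- **Weak points:** A7 needs the O1–C2 aryl ether to be formed with defined configuration at a benzylic, cation-prone carbon using a hindered ortho-bromophenol, where substitution with clean inversion is unreliable. Under t-BuLi the β-aryloxy amide can eliminate the aryloxide, and C2–H is benzylic and α to oxygen. With O4' protected, C2 cannot self-correct.
- **Comparison:** its ring closure is better precedented than the anodic closure, and its endgame is two steps shorter. The chosen plan sets against this a precursor with one stereocentre reached in eight steps from an amino acid, no substitution at the benzylic carbon, and a C2 centre that equilibrates to trans.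

Key step: step 9

## Route

Remark: flavonoid numbering (O1, C2, C3, C4, ring A C4a to C8a, ring B primed) is used throughout, also for open-chain precursors; D-tyrosine is the only source of chirality, and its diazotisation is taken to proceed with net retention.

Step 1
Reactants: 1 4,6-dibromoresorcinol (4,6-dibromobenzene-1,3-diol)
Product: 2 1,5-dibromo-2,4-bis(methoxymethoxy)benzene
Conditions: NaH (2.4 equiv), MOMCl (2.4 equiv), THF/DMF, 0 °C → rt
Reagents that add atoms: chloromethyl methyl ether (MOMCl), COCCl
Why: Williamson O-alkylation of both phenoxides; the methoxymethyl ether tolerates aryllithiums, cannot migrate to an adjacent carbanion and stabilises it by coordination.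

Step 2
Reactants: 2 1,5-dibromo-2,4-bis(methoxymethoxy)benzene; 3 prenyl bromide (1-bromo-3-methylbut-2-ene)
Product: 5 1-bromo-2,4-bis(methoxymethoxy)-5-(3-methylbut-2-en-1-yl)benzene, via aryllithium 4 (not isolated)
Conditions: n-BuLi (1.0 equiv), THF, −78 °C; CuBr·SMe2 (10 mol %), 3, −78 → 0 °C
Reagents that add atoms: none
Why: Bromine–lithium exchange of one of two equivalent bromines (the carbanionic ring resists a second exchange), then copper-catalysed SN2 allylation at the primary carbon of 3; this fixes the prenyl group at the future C6.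

Step 3
Reactants: 6 D-tyrosine
Product: 9 (2R)-2-hydroxy-3-(4-hydroxyphenyl)propanoic acid, via diazonium carboxylate 7 (not isolated), via α-lactone 8 (not isolated)
Conditions: NaNO2 (1.5 equiv), 0.5 M H2SO4 (aq), 0 °C → rt
Reagents that add atoms: water, O
Why: Diazotisation of an α-amino acid; the carboxylate displaces nitrogen with inversion to give α-lactone 8, which water opens at the same carbon with a second inversion, so the (R) configuration should be retained.

Step 4
Reactants: 9 (2R)-2-hydroxy-3-(4-hydroxyphenyl)propanoic acid
Product: 10 (2R)-2-hydroxy-3-(4-hydroxyphenyl)-N-methoxy-N-methylpropanamide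
Conditions: MeNH(OMe)·HCl, EDC·HCl, HOBt, N-methylmorpholine, CH2Cl2/DMF, 0 °C → rt
Reagents that add atoms: N,O-dimethylhydroxylamine hydrochloride, CNOC.Cl
Why: Carbodiimide/HOBt amide coupling; the amine is acylated far faster than either hydroxyl, and an α-hydroxy acid has no oxazolone pathway for racemisation.

Step 5
Reactants: 10 (2R)-2-hydroxy-3-(4-hydroxyphenyl)-N-methoxy-N-methylpropanamide
Product: 11 (2R)-2-(tert-butyldimethylsilyloxy)-3-[4-(tert-butyldimethylsilyloxy)phenyl]-N-methoxy-N-methylpropanamide
Conditions: TBSCl (2.5 equiv), imidazole, DMF, rt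
Reagents that add atoms: tert-butyldimethylsilyl chloride (TBSCl), CC(C)(C)[Si](C)(C)Cl
Why: Imidazole-promoted silylation of the phenol and the secondary alcohol removes both acidic protons before the organolithium step; both ethers are later cleaved together by fluoride.

Step 6
Reactants: 5 1-bromo-2,4-bis(methoxymethoxy)-5-(3-methylbut-2-en-1-yl)benzene; 11 (2R)-2-(tert-butyldimethylsilyloxy)-3-[4-(tert-butyldimethylsilyloxy)phenyl]-N-methoxy-N-methylpropanamide
Product: 14 (2R)-1-[2,4-bis(methoxymethoxy)-5-(3-methylbut-2-en-1-yl)phenyl]-2-(tert-butyldimethylsilyloxy)-3-[4-(tert-butyldimethylsilyloxy)phenyl]propan-1-one, via aryllithium 12 (not isolated), via lithium hemiaminal 13 (not isolated)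
Conditions: 5, n-BuLi (1.05 equiv), THF, −78 °C; then 11, −78 → −20 °C; aq. NH4Cl
Reagents that add atoms: none
Why: Bromine–lithium exchange and acylation of the aryllithium by the N-methoxy-N-methylamide; the chelated adduct 13 survives until quench, so no second addition occurs, and addition at −78 °C should outrun deprotonation at the α-silyloxy carbon, keeping the (R) centre.

Step 7
Reactants: 14 (2R)-1-[2,4-bis(methoxymethoxy)-5-(3-methylbut-2-en-1-yl)phenyl]-2-(tert-butyldimethylsilyloxy)-3-[4-(tert-butyldimethylsilyloxy)phenyl]propan-1-one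
Product: 15 (2R)-1-[2,4-bis(methoxymethoxy)-5-(3-methylbut-2-en-1-yl)phenyl]-2-hydroxy-3-(4-hydroxyphenyl)propan-1-one
Conditions: TBAF (2.5 equiv), AcOH (3 equiv), THF, 0 °C → rt
Reagents that add atoms: none
Why: Fluoride-mediated cleavage of the aryl and the α-keto silyl ethers; acetic acid buffering keeps the medium near neutral so the α-ketol is not enolised, and the acetals and the olefin are inert.

Step 8
Reactants: 15 (2R)-1-[2,4-bis(methoxymethoxy)-5-(3-methylbut-2-en-1-yl)phenyl]-2-hydroxy-3-(4-hydroxyphenyl)propan-1-one
Product: 16 (2R)-2-hydroxy-1-[2-hydroxy-4-(methoxymethoxy)-5-(3-methylbut-2-en-1-yl)phenyl]-3-(4-hydroxyphenyl)propan-1-one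
Conditions: HCl (ca. 0.2 M), MeOH/THF, 0 °C → rt, stopped at mono-cleavage
Reagents that add atoms: none
Why: Acid-catalysed transacetalisation to methanol; the acetal ortho to the ketone should go first because the protonated carbonyl relays its proton to the neighbouring ether oxygen and the released phenol is held in a hydrogen bond, while the para acetal has no such assistance.

Step 9
Reactants: 16 (2R)-2-hydroxy-1-[2-hydroxy-4-(methoxymethoxy)-5-(3-methylbut-2-en-1-yl)phenyl]-3-(4-hydroxyphenyl)propan-1-one
Product: 18 (2R,3R)-3-hydroxy-2-(4-hydroxyphenyl)-7-(methoxymethoxy)-6-(3-methylbut-2-en-1-yl)-2,3-dihydro-4H-chromen-4-one, via para-quinone methide 17 (not isolated)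
Conditions: undivided cell, graphite anode, Pt cathode, constant potential at the foot of the first anodic wave (set by cyclic voltammetry of 16), 2,6-lutidine (2 equiv), n-Bu4NPF6 (0.1 M), (CF3)2CHOH/CH2Cl2 (1:4), 0 °C, 2.0–2.2 F/mol
Reagents that add atoms: none
Why: Proposed new method: the anode takes two electrons from the ring B phenol of 16, which is hydrogen-bonded to 2,6-lutidine so that electron and proton leave together, and loss of a C2 proton gives para-quinone methide 17, whose exocyclic carbon is attacked by the ring A phenol to form O1–C2 and rearomatise ring B. The closest known reaction type is the anodic or chemical oxidation of para-alkylphenols to para-quinone methides followed by intramolecular oxa-1,6-addition of a phenol; this combination on an α-hydroxy dihydrochalcone has not been described. Ring C closes in a 6-exo-trig mode, the oxygen adding to the exocyclic end of the C2=C1' double bond. The new C2 centre is controlled by the existing C3 centre: attack anti to the C3 hydroxyl is favoured kinetically, and because the product keeps its 4'-OH the addition is reversible, so the mixture should settle in the 2,3-trans isomer with aryl and hydroxyl both equatorial, which is (2R,3R). Selectivity between the phenols rests on potential: ring B is a plain para-alkylphenol, the ring A phenol is conjugated with the ketone and hydrogen-bonded to it, and the prenyl olefin oxidises later still, so electrolysis at the first wave with about 2 F/mol should touch ring B only. Further oxidation of 18 towards the flavonol is held back by the charge limit and by the electron-poor substituents now on C2. Hexafluoroisopropanol stabilises the cationic intermediates without adding to them, and the six-membered intramolecular trap is expected to outrun base-mediated loss of the C3 proton from 17, which would give the achiral enol of a 1,2-diketone; C3 itself is not touched.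

Step 10
Reactants: 18 (2R,3R)-3-hydroxy-2-(4-hydroxyphenyl)-7-(methoxymethoxy)-6-(3-methylbut-2-en-1-yl)-2,3-dihydro-4H-chromen-4-one; 19 3-chloro-3-methylbut-1-yne
Product: 20 (2R,3R)-3-hydroxy-7-(methoxymethoxy)-6-(3-methylbut-2-en-1-yl)-2-{4-[(2-methylbut-3-yn-2-yl)oxy]phenyl}-2,3-dihydro-4H-chromen-4-one
Conditions: DBU (1.3 equiv), CuCl2·2H2O (1 mol %), MeCN, 0 °C
Reagents that add atoms: none
Why: Copper-catalysed O-propargylation of a phenol with a tertiary propargylic chloride; only the 4'-phenoxide is formed (the 3-OH is aliphatic, O7 is protected), and the low temperature limits base-induced opening of ring C.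

Step 11
Reactants: 20 (2R,3R)-3-hydroxy-7-(methoxymethoxy)-6-(3-methylbut-2-en-1-yl)-2-{4-[(2-methylbut-3-yn-2-yl)oxy]phenyl}-2,3-dihydro-4H-chromen-4-one
Product: 21 (2R,3R)-3-hydroxy-7-(methoxymethoxy)-6-(3-methylbut-2-en-1-yl)-2-{4-[(2-methylbut-3-en-2-yl)oxy]phenyl}-2,3-dihydro-4H-chromen-4-one
Conditions: H2 (1 atm), Pd/CaCO3 poisoned with Pb(OAc)2 (Lindlar catalyst), quinoline, EtOAc, rt
Reagents that add atoms: none
Why: Lindlar semi-hydrogenation of the terminal alkyne; the poisoned catalyst leaves the trisubstituted prenyl olefin, the ketone and the benzylic C–O bond alone.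

Step 12
Reactants: 21 (2R,3R)-3-hydroxy-7-(methoxymethoxy)-6-(3-methylbut-2-en-1-yl)-2-{4-[(2-methylbut-3-en-2-yl)oxy]phenyl}-2,3-dihydro-4H-chromen-4-one
Product: 23 (2R,3R)-3-hydroxy-2-[4-hydroxy-3-(3-methylbut-2-en-1-yl)phenyl]-7-(methoxymethoxy)-6-(3-methylbut-2-en-1-yl)-2,3-dihydro-4H-chromen-4-one, via ortho-dienone 22 (not isolated)
Conditions: PhNEt2, 120 °C, argon
Reagents that add atoms: none
Why: Aromatic Claisen rearrangement; the [3,3] shift delivers the terminal carbon of the 1,1-dimethylallyl ether to C3' (the two ortho positions of ring B are equivalent), turning it into a prenyl group, and dienone 22 tautomerises to the phenol; the weakly basic solvent suppresses acid-catalysed chroman formation, and any opening at C2 through the freed 4'-OH returns to the trans isomer.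

Step 13
Reactants: 23 (2R,3R)-3-hydroxy-2-[4-hydroxy-3-(3-methylbut-2-en-1-yl)phenyl]-7-(methoxymethoxy)-6-(3-methylbut-2-en-1-yl)-2,3-dihydro-4H-chromen-4-one
Product: 24 lespeflorin B1, (2R,3R)-3,7-dihydroxy-2-[4-hydroxy-3-(3-methylbut-2-en-1-yl)phenyl]-6-(3-methylbut-2-en-1-yl)-2,3-dihydro-4H-chromen-4-one
Conditions: HCl (2 M aq)/MeOH, 40 °C, short reaction time
Reagents that add atoms: none
Why: Acid-catalysed cleavage of the aryl methoxymethyl acetal; dilute acid, moderate temperature and early work-up are meant to free O7 before the phenols add to their neighbouring olefins, and neither stereocentre is involved.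

## Compound list

1 | 4,6-dibromoresorcinol (4,6-dibromobenzene-1,3-diol) | Oc1cc(O)c(Br)cc1Br | starting material
2 | 1,5-dibromo-2,4-bis(methoxymethoxy)benzene | COCOc1cc(OCOC)c(Br)cc1Br | intermediate
3 | prenyl bromide (1-bromo-3-methylbut-2-ene) | CC(C)=CCBr | starting material
4 | [5-bromo-2,4-bis(methoxymethoxy)phenyl]lithium (not isolated) | COCOc1cc(OCOC)c(Br)cc1[Li] | intermediate
5 | 1-bromo-2,4-bis(methoxymethoxy)-5-(3-methylbut-2-en-1-yl)benzene | COCOc1cc(OCOC)c(CC=C(C)C)cc1Br | intermediate
6 | D-tyrosine | N[C@H](Cc1ccc(O)cc1)C(=O)O | starting material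
7 | (2R)-2-diazonio-3-(4-hydroxyphenyl)propanoate (not isolated) | N#[N+][C@H](Cc1ccc(O)cc1)C(=O)[O-] | intermediate
8 | (3S)-3-(4-hydroxybenzyl)oxiran-2-one (not isolated) | O1[C@@H](Cc2ccc(O)cc2)C1=O | intermediate
9 | (2R)-2-hydroxy-3-(4-hydroxyphenyl)propanoic acid | O[C@H](Cc1ccc(O)cc1)C(=O)O | intermediate
10 | (2R)-2-hydroxy-3-(4-hydroxyphenyl)-N-methoxy-N-methylpropanamide | CON(C)C(=O)[C@H](O)Cc1ccc(O)cc1 | intermediate
11 | (2R)-2-(tert-butyldimethylsilyloxy)-3-[4-(tert-butyldimethylsilyloxy)phenyl]-N-methoxy-N-methylpropanamide | CON(C)C(=O)[C@H](O[Si](C)(C)C(C)(C)C)Cc1ccc(O[Si](C)(C)C(C)(C)C)cc1 | intermediate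
12 | [2,4-bis(methoxymethoxy)-5-(3-methylbut-2-en-1-yl)phenyl]lithium (not isolated) | COCOc1cc(OCOC)c(CC=C(C)C)cc1[Li] | intermediate
13 | lithium (2R)-1-[2,4-bis(methoxymethoxy)-5-(3-methylbut-2-en-1-yl)phenyl]-2-(tert-butyldimethylsilyloxy)-3-[4-(tert-butyldimethylsilyloxy)phenyl]-1-[methoxy(methyl)amino]propan-1-olate, C1 undefined (not isolated) | CON(C)C(O[Li])(c1cc(CC=C(C)C)c(OCOC)cc1OCOC)[C@H](O[Si](C)(C)C(C)(C)C)Cc1ccc(O[Si](C)(C)C(C)(C)C)cc1 | intermediate
14 | (2R)-1-[2,4-bis(methoxymethoxy)-5-(3-methylbut-2-en-1-yl)phenyl]-2-(tert-butyldimethylsilyloxy)-3-[4-(tert-butyldimethylsilyloxy)phenyl]propan-1-one | O=C(c1cc(CC=C(C)C)c(OCOC)cc1OCOC)[C@H](O[Si](C)(C)C(C)(C)C)Cc1ccc(O[Si](C)(C)C(C)(C)C)cc1 | intermediate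
15 | (2R)-1-[2,4-bis(methoxymethoxy)-5-(3-methylbut-2-en-1-yl)phenyl]-2-hydroxy-3-(4-hydroxyphenyl)propan-1-one | O=C(c1cc(CC=C(C)C)c(OCOC)cc1OCOC)[C@H](O)Cc1ccc(O)cc1 | intermediate
16 | (2R)-2-hydroxy-1-[2-hydroxy-4-(methoxymethoxy)-5-(3-methylbut-2-en-1-yl)phenyl]-3-(4-hydroxyphenyl)propan-1-one | O=C(c1cc(CC=C(C)C)c(OCOC)cc1O)[C@H](O)Cc1ccc(O)cc1 | intermediate
17 | 4-{(2R)-2-hydroxy-3-[2-hydroxy-4-(methoxymethoxy)-5-(3-methylbut-2-en-1-yl)phenyl]-3-oxopropylidene}cyclohexa-2,5-dien-1-one (not isolated) | O=C1C=CC(=C[C@@H](O)C(=O)c2cc(CC=C(C)C)c(OCOC)cc2O)C=C1 | intermediate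
18 | (2R,3R)-3-hydroxy-2-(4-hydroxyphenyl)-7-(methoxymethoxy)-6-(3-methylbut-2-en-1-yl)-2,3-dihydro-4H-chromen-4-one | Oc1ccc([C@H]2Oc3cc(OCOC)c(CC=C(C)C)cc3C(=O)[C@@H]2O)cc1 | intermediate
19 | 3-chloro-3-methylbut-1-yne | C#CC(C)(C)Cl | starting material
20 | (2R,3R)-3-hydroxy-7-(methoxymethoxy)-6-(3-methylbut-2-en-1-yl)-2-{4-[(2-methylbut-3-yn-2-yl)oxy]phenyl}-2,3-dihydro-4H-chromen-4-one | C#CC(C)(C)Oc1ccc([C@H]2Oc3cc(OCOC)c(CC=C(C)C)cc3C(=O)[C@@H]2O)cc1 | intermediate
21 | (2R,3R)-3-hydroxy-7-(methoxymethoxy)-6-(3-methylbut-2-en-1-yl)-2-{4-[(2-methylbut-3-en-2-yl)oxy]phenyl}-2,3-dihydro-4H-chromen-4-one | C=CC(C)(C)Oc1ccc([C@H]2Oc3cc(OCOC)c(CC=C(C)C)cc3C(=O)[C@@H]2O)cc1 | intermediate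
22 | (2R,3R)-3-hydroxy-7-(methoxymethoxy)-6-(3-methylbut-2-en-1-yl)-2-[3-(3-methylbut-2-en-1-yl)-4-oxocyclohexa-1,5-dien-1-yl]-2,3-dihydro-4H-chromen-4-one, ring B sp3 carbon undefined (not isolated) | CC(C)=CCC1C=C([C@H]2Oc3cc(OCOC)c(CC=C(C)C)cc3C(=O)[C@@H]2O)C=CC1=O | intermediate
23 | (2R,3R)-3-hydroxy-2-[4-hydroxy-3-(3-methylbut-2-en-1-yl)phenyl]-7-(methoxymethoxy)-6-(3-methylbut-2-en-1-yl)-2,3-dihydro-4H-chromen-4-one | CC(C)=CCc1cc([C@H]2Oc3cc(OCOC)c(CC=C(C)C)cc3C(=O)[C@@H]2O)ccc1O | intermediate
24 | lespeflorin B1, (2R,3R)-3,7-dihydroxy-2-[4-hydroxy-3-(3-methylbut-2-en-1-yl)phenyl]-6-(3-methylbut-2-en-1-yl)-2,3-dihydro-4H-chromen-4-one | CC(C)=CCc1cc([C@H]2Oc3cc(O)c(CC=C(C)C)cc3C(=O)[C@@H]2O)ccc1O | target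

## Step count and risk

Total step count: 13. Longest linear sequence: 11 steps (D-tyrosine 6 to 24, steps 3 to 13); the ring A branch (steps 1 and 2) joins at step 6.

**Step 9 (key step, proposed new method).**
- What may go wrong: base-mediated loss of the C3 proton from the quinone methide may compete with ring closure and erase the stereocentre; the cyclised phenol may be oxidised further towards the flavonol; phenoxyl radicals may couple at the electrode; the anode may fail to discriminate between ring B and the ring A phenol or the olefin.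
- Fallback (known chemistry, leaves the tyrosine skeleton): the classical chalcone epoxide route, setting out from bromide 5 and returning at 18.
  - Bromine–lithium exchange of 5 (n-BuLi, THF, −78 °C) and acylation with N-methoxy-N-methylacetamide would give 1-[2,4-bis(methoxymethoxy)-5-(3-methylbut-2-en-1-yl)phenyl]ethan-1-one F1.
  - Claisen–Schmidt condensation with 4-(methoxymethoxy)benzaldehyde (KOH, EtOH) would give (2E)-1-[2,4-bis(methoxymethoxy)-5-(3-methylbut-2-en-1-yl)phenyl]-3-[4-(methoxymethoxy)phenyl]prop-2-en-1-one F2.
  - Juliá–Colonna epoxidation (poly-L-leucine, urea–H2O2, DBU, THF; the polymer enantiomer is chosen for the (2R,3S) epoxide) would give [2,4-bis(methoxymethoxy)-5-(3-methylbut-2-en-1-yl)phenyl]{(2R,3S)-3-[4-(methoxymethoxy)phenyl]oxiran-2-yl}methanone F3.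
  - HCl in MeOH would remove the three acetals and let the freed ortho phenol open the epoxide at the benzylic carbon with inversion, giving (2R,3R)-3,7-dihydroxy-2-(4-hydroxyphenyl)-6-(3-methylbut-2-en-1-yl)-2,3-dihydro-4H-chromen-4-one F4.
  - Selective protection of the more acidic 7-OH (MOMCl 1.0 equiv, K2CO3, acetone, 0 °C) would return to 18.

**Step 8 (selective acetal cleavage).**
- What may go wrong: discrimination between the ortho and para methoxymethyl ethers may be insufficient, so both are lost or a mixture results.
- Fallback: set out from 15 and return at 16 by full removal and selective reprotection. HCl (2 M)/MeOH would cleave both acetals to (2R)-1-[2,4-dihydroxy-5-(3-methylbut-2-en-1-yl)phenyl]-2-hydroxy-3-(4-hydroxyphenyl)propan-1-one F5. One equivalent of MOMCl with K2CO3 in acetone at 0 °C would then alkylate only the para-acyl phenol, which is the most acidic hydroxyl (the ortho phenol is chelated, the ring B phenol is weaker by about two pKa units), giving 16.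

**Step 6 (aryllithium acylation).**
- What may go wrong: deprotonation of the amide at the α-silyloxy carbon would erode the C3 configuration; slow addition of the ortho-substituted aryllithium would let alkylation by the bromobutane by-product compete.
- Fallback: set out from amide 11 and return at 14 by addition to an aldehyde and oxidation. Reduction of 11 (i-Bu2AlH, THF, −78 °C) would give (2R)-2-(tert-butyldimethylsilyloxy)-3-[4-(tert-butyldimethylsilyloxy)phenyl]propanal F6. Addition of aryllithium 12 at −78 °C would give (2R)-1-[2,4-bis(methoxymethoxy)-5-(3-methylbut-2-en-1-yl)phenyl]-2-(tert-butyldimethylsilyloxy)-3-[4-(tert-butyldimethylsilyloxy)phenyl]propan-1-ol F7 as a mixture of carbinol epimers. Dess–Martin periodinane (NaHCO3, CH2Cl2) would oxidise both epimers to 14.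

**Step 12 (Claisen rearrangement).**
- What may go wrong: the α-ketol may open, dehydrogenate or contract during heating; the freed phenol may cyclise onto the new prenyl group or the rearrangement may take an abnormal course.
- Fallback: set out from phenol 18, replace steps 10 to 12 by halogenation and cross-coupling, and return at 23. NIS (1.0 equiv, MeCN, 0 °C) should iodinate ortho to the free 4'-OH to give (2R,3R)-3-hydroxy-2-(4-hydroxy-3-iodophenyl)-7-(methoxymethoxy)-6-(3-methylbut-2-en-1-yl)-2,3-dihydro-4H-chromen-4-one F8. Stille coupling with tributyl(3-methylbut-2-en-1-yl)stannane (Pd(PPh3)4, DMF, 80 °C) would give 23.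

**Step 13 (final acetal removal).**
- What may go wrong: acid-catalysed addition of the two phenols to their neighbouring olefins (chroman formation) or hydration of the olefins may compete with acetal cleavage.
- Fallback: set out from 23 and return at 24 by exchanging the acetal for a silyl ether under buffered conditions. TESOTf (excess) with 2,2'-bipyridyl in CH2Cl2 at 0 °C converts an aryl methoxymethyl ether directly into the triethylsilyl ether and silylates the two free hydroxyls, giving (2R,3R)-6-(3-methylbut-2-en-1-yl)-2-[3-(3-methylbut-2-en-1-yl)-4-(triethylsilyloxy)phenyl]-3,7-bis(triethylsilyloxy)-2,3-dihydro-4H-chromen-4-one F9. Et3N·3HF in THF would then release 24 without protic acid.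

## Further compounds

F1 | step 9 | 1-[2,4-bis(methoxymethoxy)-5-(3-methylbut-2-en-1-yl)phenyl]ethan-1-one | CC(=O)c1cc(CC=C(C)C)c(OCOC)cc1OCOC
F2 | step 9 | (2E)-1-[2,4-bis(methoxymethoxy)-5-(3-methylbut-2-en-1-yl)phenyl]-3-[4-(methoxymethoxy)phenyl]prop-2-en-1-one | O=C(/C=C/c1ccc(OCOC)cc1)c1cc(CC=C(C)C)c(OCOC)cc1OCOC
F3 | step 9 | [2,4-bis(methoxymethoxy)-5-(3-methylbut-2-en-1-yl)phenyl]{(2R,3S)-3-[4-(methoxymethoxy)phenyl]oxiran-2-yl}methanone | O=C(c1cc(CC=C(C)C)c(OCOC)cc1OCOC)[C@@H]1O[C@H]1c1ccc(OCOC)cc1
F4 | step 9 | (2R,3R)-3,7-dihydroxy-2-(4-hydroxyphenyl)-6-(3-methylbut-2-en-1-yl)-2,3-dihydro-4H-chromen-4-one | Oc1ccc([C@H]2Oc3cc(O)c(CC=C(C)C)cc3C(=O)[C@@H]2O)cc1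
F5 | step 8 | (2R)-1-[2,4-dihydroxy-5-(3-methylbut-2-en-1-yl)phenyl]-2-hydroxy-3-(4-hydroxyphenyl)propan-1-one | O=C(c1cc(CC=C(C)C)c(O)cc1O)[C@H](O)Cc1ccc(O)cc1
F6 | step 6 | (2R)-2-(tert-butyldimethylsilyloxy)-3-[4-(tert-butyldimethylsilyloxy)phenyl]propanal | O=C[C@H](O[Si](C)(C)C(C)(C)C)Cc1ccc(O[Si](C)(C)C(C)(C)C)cc1
F7 | step 6 | (2R)-1-[2,4-bis(methoxymethoxy)-5-(3-methylbut-2-en-1-yl)phenyl]-2-(tert-butyldimethylsilyloxy)-3-[4-(tert-butyldimethylsilyloxy)phenyl]propan-1-ol (C1 epimers) | OC(c1cc(CC=C(C)C)c(OCOC)cc1OCOC)[C@H](O[Si](C)(C)C(C)(C)C)Cc1ccc(O[Si](C)(C)C(C)(C)C)cc1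
F8 | step 12 | (2R,3R)-3-hydroxy-2-(4-hydroxy-3-iodophenyl)-7-(methoxymethoxy)-6-(3-methylbut-2-en-1-yl)-2,3-dihydro-4H-chromen-4-one | Oc1ccc([C@H]2Oc3cc(OCOC)c(CC=C(C)C)cc3C(=O)[C@@H]2O)cc1I
F9 | step 13 | (2R,3R)-6-(3-methylbut-2-en-1-yl)-2-[3-(3-methylbut-2-en-1-yl)-4-(triethylsilyloxy)phenyl]-3,7-bis(triethylsilyloxy)-2,3-dihydro-4H-chromen-4-one | CC(C)=CCc1cc([C@H]2Oc3cc(O[Si](CC)(CC)CC)c(CC=C(C)C)cc3C(=O)[C@@H]2O[Si](CC)(CC)CC)ccc1O[Si](CC)(CC)CC
A1 | alternative 1 | (2R,3R)-3-hydroxy-8-iodo-7-[(2-methylbut-3-en-2-yl)oxy]-2-{4-[(2-methylbut-3-en-2-yl)oxy]phenyl}-2,3-dihydro-4H-chromen-4-one | C=CC(C)(C)Oc1ccc([C@H]2Oc3c(I)c(OC(C)(C)C=C)ccc3C(=O)[C@@H]2O)cc1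
A2 | alternative 1 | (2R,3R)-3,7,4'-trihydroxy-8-iodo-6,3'-diprenylflavanone | CC(C)=CCc1cc([C@H]2Oc3c(I)c(O)c(CC=C(C)C)cc3C(=O)[C@@H]2O)ccc1O
A3 | alternative 2 | 7-(methoxymethoxy)-2,2-dimethyl-6-(3-methylbut-2-en-1-yl)-4H-1,3-benzodioxin-4-one | CC1(C)OC(=O)c2cc(CC=C(C)C)c(OCOC)cc2O1
A4 | alternative 2 | (E)-2-[4-(methoxymethoxy)-3-(3-methylbut-2-en-1-yl)phenyl]ethenyl acetate | CC(=O)O/C=C/c1ccc(OCOC)c(CC=C(C)C)c1
A5 | alternative 2 | 3-(methoxymethoxy)-4-(3-methylbut-2-en-1-yl)-6-(oxomethylidene)cyclohexa-2,4-dien-1-one | O=C=C1C=C(CC=C(C)C)C(OCOC)=CC1=O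
A6 | alternative 2 | (2R,3R)-3-acetoxy-7,4'-bis(methoxymethoxy)-6,3'-diprenylflavanone | CC(C)=CCc1cc([C@H]2Oc3cc(OCOC)c(CC=C(C)C)cc3C(=O)[C@@H]2OC(C)=O)ccc1OCOC
A7 | alternative 3 | (2R,3R)-3-[2-bromo-5-(methoxymethoxy)-4-(3-methylbut-2-en-1-yl)phenoxy]-2-(tert-butyldimethylsilyloxy)-N-methoxy-3-[4-(methoxymethoxy)-3-(3-methylbut-2-en-1-yl)phenyl]-N-methylpropanamide | CON(C)C(=O)[C@H](O[Si](C)(C)C(C)(C)C)[C@H](Oc1cc(OCOC)c(CC=C(C)C)cc1Br)c1ccc(OCOC)c(CC=C(C)C)c1
A8 | alternative 3 | (2R,3R)-3-(tert-butyldimethylsilyloxy)-7,4'-bis(methoxymethoxy)-6,3'-diprenylflavanone | CC(C)=CCc1cc([C@H]2Oc3cc(OCOC)c(CC=C(C)C)cc3C(=O)[C@@H]2O[Si](C)(C)C(C)(C)C)ccc1OCOC
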